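All constants are invented; the run is a simulation.

A single exponential cannot follow the starting material in this flask: one of its exits runs with the square of its concentration, and two others run back.

    starting material ⇌ ring (K1 = 0.33, k1 = 0.054 /min)
    2 starting material → open dimer (k2 = 0.19 /M/min)
    starting material + protic impurity → quenched substrate (k3 = 0.057 /M/min)
    starting material ⇌ dormant form (K4 = 3.7, k4 = 0.17 /min)

starting material 0.80 M; protic impurity 0.400 M; time 80 min

- percentages count the starting material that a species holds: one open dimer counts as two
- a doubled species enters its step squared and goes two at a time
- what has gone from starting material into another species counts as reacted, even if it can come back
- the reaction counts as stopped when no species that holds the starting material changes by six tenths of a point or more over the second half of the time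
- run time (flask): 80 min

* the state of affairs at 80 min: stopped, and by what, or still going (it is still moving / forward and back rates have come level / all of the starting material has reacted)
* part of the starting material gone at 80 min
* the ring standing at 80 min, as a percentage of the starting material charged
* the open dimer standing at 80 min, as a percentage of the starting material charged

So split the run in two. At first you can ignore the way back. Per unit of starting material, the open dimer takes a rate of twice the rate constant times the concentration, while the other exits together take a fixed 0.247 /min, with the protic impurity held at its charge. Integrating the dimer's share of this race, from the charge down to zero, gives a logarithm and 0.279 M of starting material in open dimer. The other 0.521 M I call the pool: starting material, ring and dormant form, counting the small quenched part with them.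

The exchange is quick: the dormant step's forward half-life of 4.1 min and the ring step's relaxation half-life of 3.18 min are both short against 80 min, so I let both reversible steps stand level. Ring is then the first equilibrium constant times the starting material, and dormant form the second, which is larger and makes the dormant form the resting state. The free fraction, the share of the pool standing as starting material, is one over one plus both constants: 0.199.

What leaves the pool for good leaves through this free part, into open dimer or quenched substrate. Replace the curve by its mean: I guess the pool falls to half, so its mean is 0.391 M. The pool then decays at 0.0104 /min and ends near 0.227 M. The mean of its two ends is 0.374 M, close to my guess. That gives 94.4% gone, 1.86% ring and 55.6% open dimer. By this reckoning the pool loses 14.6% of the charge over the second half, more than the stopping margin, so my verdict is: it is still moving.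

The forecast says: it is still moving, with 94.2% gone, 2% ring and 51.3% open dimer, on the ground that a pool of exchanging forms “drains slowly through dimerisation and quenching”.

The simulation gives: it is still moving, with 94.1% gone, 2.00% ring and 51.5% open dimer. In this flask the free fraction read at 80.0 min is 0.178, against my 0.199. The dormant form is the main reason this flask's open dimer stands short of the full charge: with the dormant step taken away both ways, open dimer goes from 51.5% to 78.3%, which is 55% of what is missing, and the verdict on the end changes.

Now read the same flask at 3.0 h. Start from its pool of 0.263 M at 80.0 min, with the protic impurity as it then stands, and the same reckoning gives a decay of 0.00608 /min, a pool of 0.143 M, and so 1.17% ring. The neighbour flask's computed ring is 1.23%.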